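(The data were computed on assumed constants, noise included.)

- The Q charge is a fixed budget, so each Q taken up in the first exchange is one Q fewer on hand for the second.

in all of them: X 0.069 M; J 0.138 M
- larch: Q 0.087 M; run made earlier
- oak: Q 0.13 M; run made earlier
- dawn: Q 0.104 M; time 5.0 min
- autumn: Q 0.0690 M; time 5.0 min

- larch (time / min: E / %, X / %): 0.500: 3.4, 14.4; 1.00: 4.6, 3.4; 1.50: 6.2, 1.0; 2.00: 8.1, 0.5; 2.50: 9.6, 0.3; 3.00: 10.4, 0; 4.00: 11.6, 0.2
- oak (time / min: E / %, X / %): 0.200: 2.3, 30.7; 0.500: 6.4, 5.7; 1.00: 10.4, 0.4; 1.50: 14.8, 0.2; 2.00: 18.1, 0; 3.00: 22.4, 0.2; 4.00: 26.6, 0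

(scatter of a reading: 0.3 percentage points)

1. which of these holds the largest part of the X at the end of dawn (E / X / G)
2. which of these holds the largest part of the X at the end of autumn (E / X / G)
3. how much E is there at the end of autumn, in percent of the X charged



- This reckoning lets each Q meet a fork, at X or on towards E, and the two earlier runs price that fork: at 4.00 min, oak's extra Q bought E at 0.241 of the X charge per equivalent, as read.
- Extending that line down to zero E gives the first-call cost, the equivalents of Q per X charged that yield no E by that time: 0.779.
- One extreme is a sharp threshold: autumn's single equivalent stands above the cost, and the line gives 5.32% of E at 4.00 min.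
- The other extreme has no threshold: a power of the Q charge through larch and oak, of order 2.07, gives 7.19%.
- If E curves upward with the charge, it lies above the line; if a threshold exists, it lies below the power.
- This reckoning takes the midpoint and raises it by larch's last ratio of readings, giving 6.97% at 5.0 min; it reads nothing about G.
- The forecast names G for dawn and G for autumn, with E at 4.5% (2.5% to 8%), lower than this reckoning, on the ground that “free Q stays small”.

    X + Q → J + G (k = 0.673 L mol⁻¹ s⁻¹)
    G + Q → J + E (k = 0.0777 L mol⁻¹ s⁻¹)
    X + G → L (k = 1.68 L mol⁻¹ s⁻¹)
    Q → D (k = 0.00174 s⁻¹)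

- Autumn ends with 7.34% of E and 12.1% of G, while dawn ends with E at 19.3%, above G at 13.7%, against the forecast's G. At 5.00 min in autumn, the first Q of each complex in L, G and E, plus D, comes to 0.752 equivalents, beside the cost of 0.779, with 17% of Q free. Raising X to 0.28 M gives a neighbouring flask with 0.246 equiv equivalents of Q, below the cost, so the reckoning leaves no margin for E. There Q is the limiting reagent, with 0% left, and E ends at 0.123%.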